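**Retrosynthetic overview**
1. The ten-membered carbocycle (ring B) is closed last by ring-closing metathesis at C9=C10; the lactone (ring A) is made first, as a butenolide, by O-acylation and metathesis.
2. Key disconnection C8–O: the (S)-2-methylbutanoate is attached with inversion (Mitsunobu) to an 8S carbinol, which installs the side chain and corrects C8 in one C–O bond formation.
3. C7–C8: zinc Barbier coupling of a 5-substituted 3-(bromomethyl)butenolide with acrolein (trans lactone, anti carbinol).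
4. C3–C4 and the C4=C5 geometry: trans-hydroalumination of an alkynol and cross-coupling with an alkyl bromide (new one-pot); the C1–O stereocentre of that bromide comes from Shi epoxidation and eliminative opening.
5. C6–O stereocentre: asymmetric alkynylation of acrolein with a silylated propargyl alcohol.

Assumption: locants C1–C15 follow germacrane numbering (lactone oxygen on C6, ester on C8, free hydroxyls on C1 and C15), and the five building blocks are bought.

Step 1
Reactants: 1 tert-butyldimethyl(prop-2-yn-1-yloxy)silane; 2 acrolein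
Product: 4 (3S)-6-[(tert-butyldimethylsilyl)oxy]hex-1-en-4-yn-3-ol, via methylzinc acetylide 3 (not isolated)
Conditions: Me2Zn (3 eq), (R,R)-ProPhenol (10 mol %), Ph3PO (20 mol %), toluene, 0 °C, slow addition of 2
Reagents that add atoms: none
Why: Dinuclear-zinc ProPhenol asymmetric alkynylation of an enal (Trost type), in which the chiral bimetallic pocket delivers the acetylide to the Re face of acrolein and sets C6 as S (the ligand antipode that gives Re-face attack is the one to use).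

Step 2
Reactants: 5 5-bromo-2-methylpent-2-ene
Product: 6 (3S)-3-(2-bromoethyl)-2,2-dimethyloxirane
Conditions: ent-Shi ketone (L-fructose-derived, 30 mol %), KHSO5 (Oxone), K2CO3, Bu4NHSO4, MeCN/CH2(OMe)2–aq. buffer pH 10.5, 0 °C
Reagents that add atoms: potassium peroxymonosulfate (KHSO5, Oxone), [K+].[O-]S(=O)(=O)OO
Why: Shi asymmetric epoxidation, in which the chiral dioxirane attacks the trisubstituted alkene through a spiro transition state and sets C1 as S (the L-fructose-derived ketone is taken because the D-fructose ketone is expected to give the R epoxide of this alkene class).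

Step 3
Reactants: 6 (3S)-3-(2-bromoethyl)-2,2-dimethyloxirane
Product: 7 {[(3S)-5-bromo-2-methylpent-1-en-3-yl]oxy}(tert-butyl)dimethylsilane
Conditions: TBSOTf, toluene, −78 °C; then DBU, −78 → 0 °C
Reagents that add atoms: tert-butyldimethylsilyl trifluoromethanesulfonate (TBSOTf), CC(C)(C)[Si](C)(C)OS(=O)(=O)C(F)(F)F
Why: Silyl-triflate-mediated eliminative epoxide opening (Noyori type), in which the silylated oxirane opens at the tertiary carbon and DBU removes a methyl proton to give the isopropenyl silyl ether, the C1–O bond never being broken so that C1 stays S.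

Step 4
Reactants: 4 (3S)-6-[(tert-butyldimethylsilyl)oxy]hex-1-en-4-yn-3-ol; 7 {[(3S)-5-bromo-2-methylpent-1-en-3-yl]oxy}(tert-butyl)dimethylsilane
Product: 9 (3S,4E,8S)-8-[(tert-butyldimethylsilyl)oxy]-5-{[(tert-butyldimethylsilyl)oxy]methyl}-9-methyldeca-1,4,9-trien-3-ol, via cyclic alkenylalanate 8 (not isolated)
Conditions: NaAlH2(OCH2CH2OMe)2 (Red-Al), THF, 0 °C; EtOAc; then 7, PdCl2(IPr)(3-chloropyridine) (3 mol %), ZnBr2 (20 mol %), THF/NMP, 25 °C
Reagents that add atoms: none
Why: Proposed new method: alkoxide-directed trans-hydroalumination (hydride to C5, aluminium to C4) gives the five-membered (Z)-alkenylalanate 8, whose alkenyl group is proposed to pass via catalytic zinc to the alkyl–palladium species formed by SN2-type oxidative addition of the primary bromide 7 to the bulky NHC–palladium catalyst, reductive elimination then forging C3–C4 with retention so that C3 ends cis to C6 while C1 and C6 are untouched; the closest known reactions are the Red-Al hydroalumination/iodination–Negishi sequence, the copper-promoted one-pot methylation and the zinc-cocatalysed palladium arylation of such alanates, and NHC–palladium Negishi couplings of unactivated alkyl bromides.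

Step 5
Reactants: 9 (3S,4E,8S)-8-[(tert-butyldimethylsilyl)oxy]-5-{[(tert-butyldimethylsilyl)oxy]methyl}-9-methyldeca-1,4,9-trien-3-ol; 10 2-(bromomethyl)prop-2-enoic acid
Product: 11 (3S,4E,8S)-8-[(tert-butyldimethylsilyl)oxy]-5-{[(tert-butyldimethylsilyl)oxy]methyl}-9-methyldeca-1,4,9-trien-3-yl 2-(bromomethyl)prop-2-enoate
Conditions: DIC, DMAP (5 mol %), CH2Cl2, −10 → 0 °C
Reagents that add atoms: none
Why: Steglich carbodiimide esterification of the bis-allylic alcohol, which touches no stereocentre, the low DMAP loading and low temperature keeping the allylic bromide intact.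

Step 6
Reactants: 11 (3S,4E,8S)-8-[(tert-butyldimethylsilyl)oxy]-5-{[(tert-butyldimethylsilyl)oxy]methyl}-9-methyldeca-1,4,9-trien-3-yl 2-(bromomethyl)prop-2-enoate
Product: 12 (5R)-3-(bromomethyl)-5-[(1E,5S)-5-[(tert-butyldimethylsilyl)oxy]-2-{[(tert-butyldimethylsilyl)oxy]methyl}-6-methylhepta-1,6-dien-1-yl]furan-2(5H)-one
Conditions: second-generation Grubbs catalyst RuCl2(=CHPh)(PCy3)(H2IMes) (5 mol %), CH2Cl2 (5 mM), 40 °C
Reagents that add atoms: none
Why: Ring-closing metathesis, in which the ruthenium alkylidene loads at the C7 vinyl group and closes onto the acrylate to give the five-membered butenolide far faster than any larger ring, C6 (same geometry, now R by CIP) and C1 being untouched.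

Step 7
Reactants: 12 (5R)-3-(bromomethyl)-5-[(1E,5S)-5-[(tert-butyldimethylsilyl)oxy]-2-{[(tert-butyldimethylsilyl)oxy]methyl}-6-methylhepta-1,6-dien-1-yl]furan-2(5H)-one; 2 acrolein
Product: 14 (4R,5R)-5-[(1E,5S)-5-[(tert-butyldimethylsilyl)oxy]-2-{[(tert-butyldimethylsilyl)oxy]methyl}-6-methylhepta-1,6-dien-1-yl]-4-[(1S)-1-hydroxyprop-2-en-1-yl]-3-methylideneoxolan-2-one, via allylzinc bromide 13 (not isolated)
Conditions: Zn dust, THF/sat. aq. NH4Cl, 0 °C → rt, 2 in excess
Reagents that add atoms: none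
Why: Zinc Barbier allylation (SE2′, Zimmerman–Traxler chair), in which the ring-locked allylzinc bonds through C7 on the face anti to the C6 side chain (trans lactone, C7 R) and, because the ring holds its γ-substituent trans to CH2Zn, the equatorial aldehyde gives the anti carbinol (C8 S).

Step 8
Reactants: 14 (4R,5R)-5-[(1E,5S)-5-[(tert-butyldimethylsilyl)oxy]-2-{[(tert-butyldimethylsilyl)oxy]methyl}-6-methylhepta-1,6-dien-1-yl]-4-[(1S)-1-hydroxyprop-2-en-1-yl]-3-methylideneoxolan-2-one; 15 (2S)-2-methylbutanoic acid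
Product: 16 (1R)-1-[(2R,3R)-2-[(1E,5S)-5-[(tert-butyldimethylsilyl)oxy]-2-{[(tert-butyldimethylsilyl)oxy]methyl}-6-methylhepta-1,6-dien-1-yl]-4-methylidene-5-oxooxolan-3-yl]prop-2-en-1-yl (2S)-2-methylbutanoate
Conditions: PPh3, DIAD, toluene, 0 °C → rt
Reagents that add atoms: none
Why: Mitsunobu esterification, in which carboxylate SN2 displacement of the activated alcohol forms the key C8–O bond and inverts C8 from S to R, the neutral conditions leaving the acid α-stereocentre, the α-methylene lactone and the silyl ethers alone.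

Step 9
Reactants: 16 (1R)-1-[(2R,3R)-2-[(1E,5S)-5-[(tert-butyldimethylsilyl)oxy]-2-{[(tert-butyldimethylsilyl)oxy]methyl}-6-methylhepta-1,6-dien-1-yl]-4-methylidene-5-oxooxolan-3-yl]prop-2-en-1-yl (2S)-2-methylbutanoate
Product: 17 (1R)-1-[(2R,3R)-2-[(1E,5S)-5-hydroxy-2-(hydroxymethyl)-6-methylhepta-1,6-dien-1-yl]-4-methylidene-5-oxooxolan-3-yl]prop-2-en-1-yl (2S)-2-methylbutanoate
Conditions: HF·pyridine, pyridine, THF, 0 °C → rt
Reagents that add atoms: none
Why: Fluoride-mediated desilylation removes both silyl ethers, while the ester, the lactone and the alkenes are inert and no stereocentre is touched.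

Step 10
Reactants: 17 (1R)-1-[(2R,3R)-2-[(1E,5S)-5-hydroxy-2-(hydroxymethyl)-6-methylhepta-1,6-dien-1-yl]-4-methylidene-5-oxooxolan-3-yl]prop-2-en-1-yl (2S)-2-methylbutanoate
Product: 18 [(3aR,4R,5Z,7S,10E,11aR)-7-hydroxy-10-(hydroxymethyl)-6-methyl-3-methylidene-2-oxo-2,3,3a,4,7,8,9,11a-octahydrocyclodeca[b]furan-4-yl] (2S)-2-methylbutanoate (CNP0526758.1)
Conditions: second-generation Hoveyda–Grubbs catalyst RuCl2(=CH-C6H4-2-OiPr)(H2IMes) (15 mol %), 1,4-benzoquinone (20 mol %), toluene (1 mM), 80 °C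
Reagents that add atoms: none
Why: Ring-closing metathesis between the C8 vinyl group and the C1 isopropenyl carbinol closes the ten-membered ring, the low-strain cis,cis-cyclodeca-1,6-diene core held by the trans-fused lactone making the ring-cis (Z) C9=C10 alkene the thermodynamic product, and no stereocentre is touched.

**Compound list**
1 | tert-butyldimethyl(prop-2-yn-1-yloxy)silane | C#CCO[Si](C)(C)C(C)(C)C | starting material
2 | acrolein (prop-2-enal) | C=CC=O | starting material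
3 | methyl{3-[(tert-butyldimethylsilyl)oxy]prop-1-yn-1-yl}zinc | C[Zn]C#CCO[Si](C)(C)C(C)(C)C | intermediate
4 | (3S)-6-[(tert-butyldimethylsilyl)oxy]hex-1-en-4-yn-3-ol | C=C[C@H](O)C#CCO[Si](C)(C)C(C)(C)C | intermediate
5 | 5-bromo-2-methylpent-2-ene | CC(C)=CCCBr | starting material
6 | (3S)-3-(2-bromoethyl)-2,2-dimethyloxirane | CC1(C)O[C@H]1CCBr | intermediate
7 | {[(3S)-5-bromo-2-methylpent-1-en-3-yl]oxy}(tert-butyl)dimethylsilane | C=C(C)[C@@H](O[Si](C)(C)C(C)(C)C)CCBr | intermediate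
8 | sodium (5S)-5-ethenyl-2,2-bis(2-methoxyethoxy)-3-{[(tert-butyldimethylsilyl)oxy]methyl}-2,5-dihydro-1,2-oxaaluminol-2-uide (cyclic alkenylalanate, Al on C4, O on C6) | C=C[C@@H]1O[Al-](OCCOC)(OCCOC)C(CO[Si](C)(C)C(C)(C)C)=C1.[Na+] | intermediate
9 | (3S,4E,8S)-8-[(tert-butyldimethylsilyl)oxy]-5-{[(tert-butyldimethylsilyl)oxy]methyl}-9-methyldeca-1,4,9-trien-3-ol | C=C[C@H](O)/C=C(/CO[Si](C)(C)C(C)(C)C)CC[C@H](O[Si](C)(C)C(C)(C)C)C(C)=C | intermediate
10 | 2-(bromomethyl)prop-2-enoic acid | C=C(CBr)C(=O)O | starting material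
11 | (3S,4E,8S)-8-[(tert-butyldimethylsilyl)oxy]-5-{[(tert-butyldimethylsilyl)oxy]methyl}-9-methyldeca-1,4,9-trien-3-yl 2-(bromomethyl)prop-2-enoate | C=C[C@H](OC(=O)C(=C)CBr)/C=C(/CO[Si](C)(C)C(C)(C)C)CC[C@H](O[Si](C)(C)C(C)(C)C)C(C)=C | intermediate
12 | (5R)-3-(bromomethyl)-5-[(1E,5S)-5-[(tert-butyldimethylsilyl)oxy]-2-{[(tert-butyldimethylsilyl)oxy]methyl}-6-methylhepta-1,6-dien-1-yl]furan-2(5H)-one | BrCC1=C[C@@H](/C=C(/CO[Si](C)(C)C(C)(C)C)CC[C@H](O[Si](C)(C)C(C)(C)C)C(C)=C)OC1=O | intermediate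
13 | bromo{[(5R)-5-[(1E,5S)-5-[(tert-butyldimethylsilyl)oxy]-2-{[(tert-butyldimethylsilyl)oxy]methyl}-6-methylhepta-1,6-dien-1-yl]-2-oxo-2,5-dihydrofuran-3-yl]methyl}zinc | Br[Zn]CC1=C[C@@H](/C=C(/CO[Si](C)(C)C(C)(C)C)CC[C@H](O[Si](C)(C)C(C)(C)C)C(C)=C)OC1=O | intermediate
14 | (4R,5R)-5-[(1E,5S)-5-[(tert-butyldimethylsilyl)oxy]-2-{[(tert-butyldimethylsilyl)oxy]methyl}-6-methylhepta-1,6-dien-1-yl]-4-[(1S)-1-hydroxyprop-2-en-1-yl]-3-methylideneoxolan-2-one | C=C1C(=O)O[C@H](/C=C(/CO[Si](C)(C)C(C)(C)C)CC[C@H](O[Si](C)(C)C(C)(C)C)C(C)=C)[C@H]1[C@@H](O)C=C | intermediate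
15 | (2S)-2-methylbutanoic acid | CC[C@H](C)C(=O)O | starting material
16 | (1R)-1-[(2R,3R)-2-[(1E,5S)-5-[(tert-butyldimethylsilyl)oxy]-2-{[(tert-butyldimethylsilyl)oxy]methyl}-6-methylhepta-1,6-dien-1-yl]-4-methylidene-5-oxooxolan-3-yl]prop-2-en-1-yl (2S)-2-methylbutanoate | C=C1C(=O)O[C@H](/C=C(/CO[Si](C)(C)C(C)(C)C)CC[C@H](O[Si](C)(C)C(C)(C)C)C(C)=C)[C@H]1[C@H](OC(=O)[C@@H](C)CC)C=C | intermediate
17 | (1R)-1-[(2R,3R)-2-[(1E,5S)-5-hydroxy-2-(hydroxymethyl)-6-methylhepta-1,6-dien-1-yl]-4-methylidene-5-oxooxolan-3-yl]prop-2-en-1-yl (2S)-2-methylbutanoate | C=C1C(=O)O[C@H](/C=C(/CO)CC[C@H](O)C(C)=C)[C@H]1[C@H](OC(=O)[C@@H](C)CC)C=C | intermediate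
18 | [(3aR,4R,5Z,7S,10E,11aR)-7-hydroxy-10-(hydroxymethyl)-6-methyl-3-methylidene-2-oxo-2,3,3a,4,7,8,9,11a-octahydrocyclodeca[b]furan-4-yl] (2S)-2-methylbutanoate | C=C1C(=O)O[C@@H]2/C=C(/CO)CC[C@H](O)/C(C)=C\[C@@H](OC(=O)[C@@H](C)CC)[C@@H]12 | target

**Step count and risks**

Total step count: 10. Longest linear sequence: 9 steps (5 → 6 → 7 → 9 → 11 → 12 → 14 → 16 → 17 → 18).

The three steps most likely to fail are steps 4, 8 and 10.

Step 4 is the proposed new one-pot coupling. The alanate may transfer its alkenyl group too slowly, lose the neighbouring silyloxy group to give an allene, or the alkyl–palladium species may undergo β-hydride elimination. The fallback uses known chemistry, sets out from 4 (with 7) and comes back at 9. Compound 4 is treated with Red-Al (THF, 0 °C) and the alanate is quenched with I2 at −78 °C to give (3S,4Z)-6-[(tert-butyldimethylsilyl)oxy]-5-iodohexa-1,4-dien-3-ol F1. Bromide 7 is converted with Zn dust and LiCl (THF, 50 °C) into {(3S)-3-[(tert-butyldimethylsilyl)oxy]-4-methylpent-4-en-1-yl}zinc bromide F2. Negishi coupling of F1 with excess F2 (PdCl2(dppf), THF, 40 °C) gives 9.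

Step 8 may suffer from SN2′ attack at the vinyl terminus, elimination towards C7, or slow reaction of the β-branched carbinol with a weakly acidic aliphatic acid. The fallback separates inversion from acylation, sets out from 14 and comes back at 16. Mitsunobu reaction of 14 with the small, more acidic formic acid (PPh3, DIAD) gives the inverted formate (1R)-1-[(2R,3R)-2-[(1E,5S)-5-[(tert-butyldimethylsilyl)oxy]-2-{[(tert-butyldimethylsilyl)oxy]methyl}-6-methylhepta-1,6-dien-1-yl]-4-methylidene-5-oxooxolan-3-yl]prop-2-en-1-yl formate F3. Mild methanolysis (KHCO3, MeOH/H2O, 0 °C) frees (4R,5R)-5-[(1E,5S)-5-[(tert-butyldimethylsilyl)oxy]-2-{[(tert-butyldimethylsilyl)oxy]methyl}-6-methylhepta-1,6-dien-1-yl]-4-[(1R)-1-hydroxyprop-2-en-1-yl]-3-methylideneoxolan-2-one F4. Steglich esterification of F4 with 15 (DIC, DMAP cat., CH2Cl2, 0 °C) proceeds with retention and gives 16.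

Step 10 may stall because the hindered 1,1-disubstituted alkene reacts slowly, giving oligomers or allylic-alcohol isomerisation instead of the trisubstituted ring alkene. The fallback closes the ring before the C8–O coupling, sets out from 14 and comes back at 18. Ring-closing metathesis of 14, whose free allylic C8 hydroxyl speeds loading of the catalyst (second-generation Grubbs catalyst, toluene, 1 mM, 80 °C), gives (3aR,4S,5Z,7S,10E,11aR)-7-[(tert-butyldimethylsilyl)oxy]-10-{[(tert-butyldimethylsilyl)oxy]methyl}-4-hydroxy-6-methyl-3-methylidene-3a,4,7,8,9,11a-hexahydrocyclodeca[b]furan-2(3H)-one F5. Mitsunobu esterification of F5 with 15 (PPh3, DIAD) gives [(3aR,4R,5Z,7S,10E,11aR)-7-[(tert-butyldimethylsilyl)oxy]-10-{[(tert-butyldimethylsilyl)oxy]methyl}-6-methyl-3-methylidene-2-oxo-2,3,3a,4,7,8,9,11a-octahydrocyclodeca[b]furan-4-yl] (2S)-2-methylbutanoate F6. HF·pyridine then gives 18.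

**Further compounds**
F1 | step 4 | (3S,4Z)-6-[(tert-butyldimethylsilyl)oxy]-5-iodohexa-1,4-dien-3-ol | C=C[C@H](O)/C=C(/CO[Si](C)(C)C(C)(C)C)I
F2 | step 4 | {(3S)-3-[(tert-butyldimethylsilyl)oxy]-4-methylpent-4-en-1-yl}zinc bromide | C=C(C)[C@@H](O[Si](C)(C)C(C)(C)C)CC[Zn]Br
F3 | step 8 | (1R)-1-[(2R,3R)-2-[(1E,5S)-5-[(tert-butyldimethylsilyl)oxy]-2-{[(tert-butyldimethylsilyl)oxy]methyl}-6-methylhepta-1,6-dien-1-yl]-4-methylidene-5-oxooxolan-3-yl]prop-2-en-1-yl formate | C=C1C(=O)O[C@H](/C=C(/CO[Si](C)(C)C(C)(C)C)CC[C@H](O[Si](C)(C)C(C)(C)C)C(C)=C)[C@H]1[C@H](OC=O)C=C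
F4 | step 8 | (4R,5R)-5-[(1E,5S)-5-[(tert-butyldimethylsilyl)oxy]-2-{[(tert-butyldimethylsilyl)oxy]methyl}-6-methylhepta-1,6-dien-1-yl]-4-[(1R)-1-hydroxyprop-2-en-1-yl]-3-methylideneoxolan-2-one | C=C1C(=O)O[C@H](/C=C(/CO[Si](C)(C)C(C)(C)C)CC[C@H](O[Si](C)(C)C(C)(C)C)C(C)=C)[C@H]1[C@H](O)C=C
F5 | step 10 | (3aR,4S,5Z,7S,10E,11aR)-7-[(tert-butyldimethylsilyl)oxy]-10-{[(tert-butyldimethylsilyl)oxy]methyl}-4-hydroxy-6-methyl-3-methylidene-3a,4,7,8,9,11a-hexahydrocyclodeca[b]furan-2(3H)-one | C=C1C(=O)O[C@@H]2/C=C(/CO[Si](C)(C)C(C)(C)C)CC[C@H](O[Si](C)(C)C(C)(C)C)/C(C)=C\[C@H](O)[C@@H]12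
F6 | step 10 | [(3aR,4R,5Z,7S,10E,11aR)-7-[(tert-butyldimethylsilyl)oxy]-10-{[(tert-butyldimethylsilyl)oxy]methyl}-6-methyl-3-methylidene-2-oxo-2,3,3a,4,7,8,9,11a-octahydrocyclodeca[b]furan-4-yl] (2S)-2-methylbutanoate | C=C1C(=O)O[C@@H]2/C=C(/CO[Si](C)(C)C(C)(C)C)CC[C@H](O[Si](C)(C)C(C)(C)C)/C(C)=C\[C@@H](OC(=O)[C@@H](C)CC)[C@@H]12
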